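**Retrosynthetic overview** (primed locants = unit 2, the dihydrobenzofuran that carries the 2,4-dihydroxyphenyl group)
1. Target 25 comes from its octamethyl ether 24 by global O-demethylation; the stilbene C6–Cα bond comes from a Heck reaction of aryl chloride 22.
2. Each dihydrofuran ring is a 3,4-diarylchroman-2-one that has lost its lactone carbonyl carbon: the ring-opened α-aryl acid is decarboxylated oxidatively to the C2′ (later C2) benzylic cation, and the ortho oxygen on the C3′ (C3) aryl ring closes O1′–C2′ (O1–C2).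
3. Feature used: in ring O1′–C2′–C3′–C3a′–C7a′ the carbon C2′ bears the 2,4-dioxygenated aryl ring, so its cation is exceptionally stabilised, and C3′/C2′ map onto C4/C3 of a coumarin. Unit 1 repeats the pattern with a 4-oxygenated aryl ring on C2.
4. C3′ and C3 are set by Rh-catalysed asymmetric 1,4-arylation of 7-chloro-5-methoxycoumarin 6, first with 7, then with unit-2 boronate 15 (C3–C6′ bond). The C2′/C2 aryl groups enter by ester α-arylation. The phenol oxygen is carried as a MOM ether, because a free hydroxy acid would relactonise and a free phenol is itself oxidisable; MOM is shed in the ring closure.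
5. Ring order: coumarin 6 → chromanone 8 → unit-2 dihydrofuran 14 (step 8) → chromanone 16 → unit-1 dihydrofuran 22 (step 14) → stilbene → deprotection.

Key step: step 8

Remark on stereochemistry: the target SMILES is read as (2R,3R,2′R,3′R), both dihydrofuran rings trans.
Assumption: (R)-Segphos–Rh is taken to arylate coumarin 6 with the facial sense it shows on simple coumarins, which gives the 4R lactones; if the 5-methoxy group reverses it, (S)-Segphos is used.

**Step 1**
Reactants: 1 4-chloro-2,6-difluorobenzaldehyde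
Product: 2 4-chloro-2,6-dimethoxybenzaldehyde
Conditions: NaOMe (2.3 equiv), MeOH/THF, 0 → 50 °C
Reagents that add atoms: sodium methoxide, C[O-].[Na+]
Why: Double SNAr; both fluorides are ortho to the formyl group and far better leaving groups than the para chloride, which should survive at this temperature.

**Step 2**
Reactants: 2 4-chloro-2,6-dimethoxybenzaldehyde
Product: 3 4-chloro-2-hydroxy-6-methoxybenzaldehyde
Conditions: BCl3 (1.2 equiv), CH2Cl2, −78 → 0 °C; H2O
Reagents that add atoms: none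
Why: Chelation-controlled mono-demethylation; BCl3 bound to the aldehyde oxygen cleaves one ortho methyl ether, and the resulting six-membered aryloxyboron chelate resists a second cleavage.

**Step 3**
Reactants: 3 4-chloro-2-hydroxy-6-methoxybenzaldehyde; 4 ethyl (triphenylphosphoranylidene)acetate
Product: 6 7-chloro-5-methoxy-2H-chromen-2-one, via cinnamate ester 5 (not isolated)
Conditions: PhNEt2, reflux
Reagents that add atoms: none
Why: Wittig olefination followed in the same pot by thermal E/Z isomerisation and lactonisation with loss of ethanol, the usual one-pot coumarin synthesis from salicylaldehydes and stabilised ylides.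

**Step 4**
Reactants: 6 7-chloro-5-methoxy-2H-chromen-2-one; 7 3,5-dimethoxyphenylboronic acid
Product: 8 (4R)-7-chloro-4-(3,5-dimethoxyphenyl)-5-methoxy-3,4-dihydro-2H-chromen-2-one
Conditions: 7 (5 equiv), Rh(acac)(C2H4)2 (3 mol%), (R)-Segphos (3.3 mol%), dioxane/H2O (10:1), 60 °C
Reagents that add atoms: none
Why: Hayashi–Miyaura Rh-catalysed asymmetric 1,4-addition to a coumarin; the ligand-controlled aryl transfer to one face of C4 sets the future C3′ as 4R, and the aryl chloride is inert to Rh(I).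

**Step 5**
Reactants: 8 (4R)-7-chloro-4-(3,5-dimethoxyphenyl)-5-methoxy-3,4-dihydro-2H-chromen-2-one
Product: 10 methyl (3R)-3-[4-chloro-2-methoxy-6-(methoxymethoxy)phenyl]-3-(3,5-dimethoxyphenyl)propanoate, via sodium phenoxide 9 (not isolated)
Conditions: NaOMe (1.05 equiv), MeOH/THF, 0 °C; concentrate; MOMCl (1.3 equiv), DMF, 0 °C → rt
Reagents that add atoms: sodium methoxide, C[O-].[Na+]; chloromethyl methyl ether, COCCl
Why: Methanolysis of the aryl lactone (the phenoxide cannot reclose because that would expel methoxide) followed by Williamson O-alkylation of the phenoxide; C3 is not touched.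

**Step 6**
Reactants: 10 methyl (3R)-3-[4-chloro-2-methoxy-6-(methoxymethoxy)phenyl]-3-(3,5-dimethoxyphenyl)propanoate; 11 1-bromo-2,4-dimethoxybenzene
Product: 12 methyl (3R)-3-[4-chloro-2-methoxy-6-(methoxymethoxy)phenyl]-2-(2,4-dimethoxyphenyl)-3-(3,5-dimethoxyphenyl)propanoate (both C2 epimers)
Conditions: 11 (1.3 equiv), LiHMDS (2.3 equiv), Pd(dba)2 (5 mol%), P(t-Bu)3 (5 mol%), toluene, rt → 50 °C; aq. NH4Cl
Reagents that add atoms: none
Why: Pd-catalysed α-arylation of an ester enolate; the aryl bromide should undergo oxidative addition faster than the substrate's aryl chloride, the bulky phosphine favours reductive elimination over β-hydride loss, and the C2 configuration is irrelevant because step 8 erases it.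

**Step 7**
Reactants: 12 methyl (3R)-3-[4-chloro-2-methoxy-6-(methoxymethoxy)phenyl]-2-(2,4-dimethoxyphenyl)-3-(3,5-dimethoxyphenyl)propanoate
Product: 13 (3R)-3-[4-chloro-2-methoxy-6-(methoxymethoxy)phenyl]-2-(2,4-dimethoxyphenyl)-3-(3,5-dimethoxyphenyl)propanoic acid (both C2 epimers)
Conditions: LiOH·H2O (10 equiv), THF/MeOH/H2O, 60 °C; 1 M HCl to pH 3–4, 0 °C
Reagents that add atoms: lithium hydroxide, [Li+].[OH-]
Why: Saponification; with the phenol masked the acid cannot lactonise and can be purified, and cold, brief acidification leaves the MOM acetal intact.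

**Step 8**
Reactants: 13 (3R)-3-[4-chloro-2-methoxy-6-(methoxymethoxy)phenyl]-2-(2,4-dimethoxyphenyl)-3-(3,5-dimethoxyphenyl)propanoic acid
Product: 14 (2R,3R)-6-chloro-2-(2,4-dimethoxyphenyl)-3-(3,5-dimethoxyphenyl)-4-methoxy-2,3-dihydro-1-benzofuran
Conditions: undivided cell, graphite anode/Pt cathode, constant current (charge limited to ca. 2.2 F mol−1), 2,4,6-collidine (1.5 equiv), HFIP (5 equiv), n-Bu4NPF6 (0.1 M), CH2Cl2, rt
Reagents that add atoms: none
Why: Proposed new method: the carboxylate of 13 (collidine as base) is oxidised at the anode with help from the neighbouring 2,4-dimethoxyphenyl ring, CO2 is expelled, and the C2′ benzylic radical is oxidised at once to the 2,4-dimethoxybenzylic cation; the oxygen of the ortho MOM ether on the C3′ aryl ring adds to it and the oxonium ion sheds the methoxymethyl cation to HFIP, so that the chromanone skeleton has lost exactly its carbonyl carbon. The closest known reaction types are the Hofer–Moest (non-Kolbe) decarboxylative etherification of arylacetic acids and the O-5 participation of ortho-alkoxyaryl groups that ends in dealkylative dihydrobenzofuran formation. The ring closes in a 5-exo-trig mode on the quinone-methide-like cation (its C2′=C1″ bond lies outside the new ring) and forms O1′–C2′. The new centre C2′ is set under substrate control by C3′: the oxygen adds to the face that leaves the 2,4-dimethoxyphenyl group anti to the 3,5-dimethoxyphenyl group, and the trans ring is also the more stable isomer, while C3′ itself is not touched and both C2 epimers of 13 converge on one cation. The step needs electron loss at the carboxylate before the arenes and ring closure before proton loss from C3′; the masked phenol and the chlorine keep the A ring hard to oxidise, the limited charge protects the product, and the nucleophile sits five atoms from the cation.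

**Step 9**
Reactants: 14 (2R,3R)-6-chloro-2-(2,4-dimethoxyphenyl)-3-(3,5-dimethoxyphenyl)-4-methoxy-2,3-dihydro-1-benzofuran
Product: 15 2-[(2R,3R)-2-(2,4-dimethoxyphenyl)-3-(3,5-dimethoxyphenyl)-4-methoxy-2,3-dihydro-1-benzofuran-6-yl]-4,4,5,5-tetramethyl-1,3,2-dioxaborolane
Conditions: B2pin2 (1.5 equiv), Pd2(dba)3 (2 mol%), XPhos (8 mol%), KOAc (3 equiv), dioxane, 100 °C
Reagents that add atoms: bis(pinacolato)diboron, CC1(C)OB(OC1(C)C)B1OC(C)(C)C(C)(C)O1
Why: Miyaura borylation of an aryl chloride with a dialkylbiarylphosphine–Pd catalyst; the ethers and the benzylic C–O bond are inert to the weakly basic conditions.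

**Step 10**
Reactants: 15 unit-2 pinacol boronate; 6 7-chloro-5-methoxy-2H-chromen-2-one
Product: 16 (4R)-7-chloro-4-[(2R,3R)-2-(2,4-dimethoxyphenyl)-3-(3,5-dimethoxyphenyl)-4-methoxy-2,3-dihydro-1-benzofuran-6-yl]-5-methoxy-3,4-dihydro-2H-chromen-2-one
Conditions: 6 (3 equiv), Rh(acac)(C2H4)2 (5 mol%), (R)-Segphos (5.5 mol%), KOH (0.2 equiv), dioxane/H2O (10:1), 60 °C
Reagents that add atoms: none
Why: Second Hayashi–Miyaura 1,4-addition, run with the coumarin in excess because the boronate is the valuable partner; it forms the C3–C6′ bond and sets C3 (4R in 16) under catalyst control, the remote C2′/C3′ centres being expected to have little influence.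

**Step 11**
Reactants: 16 the unit-1 chromanone
Product: 18 methyl (3R)-3-[4-chloro-2-methoxy-6-(methoxymethoxy)phenyl]-3-[(2R,3R)-2-(2,4-dimethoxyphenyl)-3-(3,5-dimethoxyphenyl)-4-methoxy-2,3-dihydro-1-benzofuran-6-yl]propanoate, via sodium phenoxide 17 (not isolated)
Conditions: NaOMe (1.05 equiv), MeOH/THF, 0 °C; concentrate; MOMCl (1.3 equiv), DMF, 0 °C → rt
Reagents that add atoms: sodium methoxide, C[O-].[Na+]; chloromethyl methyl ether, COCCl
Why: Lactone methanolysis and Williamson O-alkylation as in step 5; the basic conditions leave the unit-2 dihydrofuran ring alone.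

**Step 12**
Reactants: 18 the MOM ether methyl ester; 19 4-bromoanisole
Product: 20 methyl (3R)-3-[4-chloro-2-methoxy-6-(methoxymethoxy)phenyl]-3-[(2R,3R)-2-(2,4-dimethoxyphenyl)-3-(3,5-dimethoxyphenyl)-4-methoxy-2,3-dihydro-1-benzofuran-6-yl]-2-(4-methoxyphenyl)propanoate (both C2 epimers)
Conditions: 19 (1.3 equiv), LiHMDS (2.3 equiv), Pd(dba)2 (5 mol%), P(t-Bu)3 (5 mol%), toluene, rt → 50 °C; aq. NH4Cl
Reagents that add atoms: none
Why: Pd-catalysed ester enolate α-arylation as in step 6, bromide before chloride; the new C2 centre need not be controlled.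

**Step 13**
Reactants: 20 the α-(4-methoxyphenyl) ester
Product: 21 (3R)-3-[4-chloro-2-methoxy-6-(methoxymethoxy)phenyl]-3-[(2R,3R)-2-(2,4-dimethoxyphenyl)-3-(3,5-dimethoxyphenyl)-4-methoxy-2,3-dihydro-1-benzofuran-6-yl]-2-(4-methoxyphenyl)propanoic acid (both C2 epimers)
Conditions: LiOH·H2O (10 equiv), THF/MeOH/H2O, 60 °C; 1 M HCl to pH 3–4, 0 °C
Reagents that add atoms: lithium hydroxide, [Li+].[OH-]
Why: Saponification as in step 7; neither the MOM acetal nor the unit-2 benzylic ether is expected to ionise during the cold, brief acidification.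

**Step 14**
Reactants: 21 the unit-1 MOM-protected acid
Product: 22 (2R,3R)-6-chloro-3-[(2R,3R)-2-(2,4-dimethoxyphenyl)-3-(3,5-dimethoxyphenyl)-4-methoxy-2,3-dihydro-1-benzofuran-6-yl]-4-methoxy-2-(4-methoxyphenyl)-2,3-dihydro-1-benzofuran
Conditions: undivided cell, graphite anode/Pt cathode, constant current (charge limited to ca. 2.2 F mol−1), 2,4,6-collidine (1.5 equiv), HFIP (5 equiv), n-Bu4NPF6 (0.1 M), CH2Cl2, rt
Reagents that add atoms: none
Why: Proposed new method: as in step 8, anodic oxidation of the carboxylate releases CO2 and, after a second electron transfer, the 4-methoxybenzylic C2 cation, which the ortho MOM-ether oxygen captures in a 5-exo closure with loss of the methoxymethyl cation, the C2 aryl group settling trans to the bulky C3 substituent under control by C3; the closest known reaction type is the Hofer–Moest decarboxylative etherification of arylacetic acids, and the charge is limited so that the electron-rich unit-2 ring is not attacked once the carboxylate is consumed.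

**Step 15**
Reactants: 22 the bis(dihydrobenzofuran) chloride; 23 4-methoxystyrene
Product: 24 (2R,3R)-3-[(2R,3R)-2-(2,4-dimethoxyphenyl)-3-(3,5-dimethoxyphenyl)-4-methoxy-2,3-dihydro-1-benzofuran-6-yl]-4-methoxy-2-(4-methoxyphenyl)-6-[(E)-2-(4-methoxyphenyl)ethenyl]-2,3-dihydro-1-benzofuran
Conditions: 23 (2 equiv), Pd2(dba)3 (2.5 mol%), P(t-Bu)3·HBF4 (10 mol%), Cy2NMe (1.5 equiv), dioxane, 110 °C
Reagents that add atoms: none
Why: Mizoroki–Heck reaction of an aryl chloride with a Pd/P(t-Bu)3 catalyst; the neutral pathway should give β-arylation and the E-stilbene, and no stereocentre is involved.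

**Step 16**
Reactants: 24 the octamethyl ether
Product: 25 (2R,3R)-3-[(2R,3R)-2-(2,4-dihydroxyphenyl)-3-(3,5-dihydroxyphenyl)-4-hydroxy-2,3-dihydro-1-benzofuran-6-yl]-2-(4-hydroxyphenyl)-6-[(E)-2-(4-hydroxyphenyl)ethenyl]-2,3-dihydro-1-benzofuran-4-ol (CNP0118407.2)
Conditions: BBr3 (24 equiv), CH2Cl2, −78 °C → rt; ice-water
Reagents that add atoms: none
Why: Lewis-acid cleavage of all eight aryl methyl ethers; C3 and C3′ are not ionisable, and a benzylic C2–O or C2′–O bond that opens under BBr3 should reclose on quench to the trans ring, the more stable isomer.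

**Compound list**
1 | 4-chloro-2,6-difluorobenzaldehyde | O=Cc1c(F)cc(Cl)cc1F | starting material
2 | 4-chloro-2,6-dimethoxybenzaldehyde | O=Cc1c(OC)cc(Cl)cc1OC | intermediate
3 | 4-chloro-2-hydroxy-6-methoxybenzaldehyde | O=Cc1c(O)cc(Cl)cc1OC | intermediate
4 | ethyl (triphenylphosphoranylidene)acetate | CCOC(=O)C=P(c1ccccc1)(c1ccccc1)c1ccccc1 | starting material
5 | ethyl (E)-3-(4-chloro-2-hydroxy-6-methoxyphenyl)prop-2-enoate | CCOC(=O)/C=C/c1c(O)cc(Cl)cc1OC | intermediate
6 | 7-chloro-5-methoxy-2H-chromen-2-one | O=C1C=Cc2c(OC)cc(Cl)cc2O1 | intermediate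
7 | 3,5-dimethoxyphenylboronic acid | COc1cc(cc(OC)c1)B(O)O | starting material
8 | (4R)-7-chloro-4-(3,5-dimethoxyphenyl)-5-methoxy-3,4-dihydro-2H-chromen-2-one | O=C1C[C@H](c2cc(OC)cc(OC)c2)c2c(OC)cc(Cl)cc2O1 | intermediate
9 | sodium 5-chloro-2-[(1R)-1-(3,5-dimethoxyphenyl)-3-methoxy-3-oxopropyl]-3-methoxyphenolate | COC(=O)C[C@H](c1cc(OC)cc(OC)c1)c1c(OC)cc(Cl)cc1[O-].[Na+] | intermediate
10 | methyl (3R)-3-[4-chloro-2-methoxy-6-(methoxymethoxy)phenyl]-3-(3,5-dimethoxyphenyl)propanoate | COC(=O)C[C@H](c1cc(OC)cc(OC)c1)c1c(OC)cc(Cl)cc1OCOC | intermediate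
11 | 1-bromo-2,4-dimethoxybenzene | COc1ccc(Br)c(OC)c1 | starting material
12 | methyl (3R)-3-[4-chloro-2-methoxy-6-(methoxymethoxy)phenyl]-2-(2,4-dimethoxyphenyl)-3-(3,5-dimethoxyphenyl)propanoate, C2 epimers | COC(=O)C(c1ccc(OC)cc1OC)[C@H](c1cc(OC)cc(OC)c1)c1c(OC)cc(Cl)cc1OCOC | intermediate
13 | (3R)-3-[4-chloro-2-methoxy-6-(methoxymethoxy)phenyl]-2-(2,4-dimethoxyphenyl)-3-(3,5-dimethoxyphenyl)propanoic acid, C2 epimers | OC(=O)C(c1ccc(OC)cc1OC)[C@H](c1cc(OC)cc(OC)c1)c1c(OC)cc(Cl)cc1OCOC | intermediate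
14 | (2R,3R)-6-chloro-2-(2,4-dimethoxyphenyl)-3-(3,5-dimethoxyphenyl)-4-methoxy-2,3-dihydro-1-benzofuran | Clc1cc(OC)c2c(c1)O[C@@H](c1ccc(OC)cc1OC)[C@@H]2c1cc(OC)cc(OC)c1 | intermediate
15 | 2-[(2R,3R)-2-(2,4-dimethoxyphenyl)-3-(3,5-dimethoxyphenyl)-4-methoxy-2,3-dihydro-1-benzofuran-6-yl]-4,4,5,5-tetramethyl-1,3,2-dioxaborolane | CC1(C)OB(OC1(C)C)c1cc(OC)c2c(c1)O[C@@H](c1ccc(OC)cc1OC)[C@@H]2c1cc(OC)cc(OC)c1 | intermediate
16 | (4R)-7-chloro-4-[(2R,3R)-2-(2,4-dimethoxyphenyl)-3-(3,5-dimethoxyphenyl)-4-methoxy-2,3-dihydro-1-benzofuran-6-yl]-5-methoxy-3,4-dihydro-2H-chromen-2-one | O=C1C[C@H](c2cc(OC)c3c(c2)O[C@@H](c2ccc(OC)cc2OC)[C@@H]3c2cc(OC)cc(OC)c2)c2c(OC)cc(Cl)cc2O1 | intermediate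
17 | sodium phenolate of the ring-opened methyl ester of 16 | COC(=O)C[C@H](c1cc(OC)c2c(c1)O[C@@H](c1ccc(OC)cc1OC)[C@@H]2c1cc(OC)cc(OC)c1)c1c(OC)cc(Cl)cc1[O-].[Na+] | intermediate
18 | methyl (3R)-3-[4-chloro-2-methoxy-6-(methoxymethoxy)phenyl]-3-[(2R,3R)-2-(2,4-dimethoxyphenyl)-3-(3,5-dimethoxyphenyl)-4-methoxy-2,3-dihydro-1-benzofuran-6-yl]propanoate | COC(=O)C[C@H](c1cc(OC)c2c(c1)O[C@@H](c1ccc(OC)cc1OC)[C@@H]2c1cc(OC)cc(OC)c1)c1c(OC)cc(Cl)cc1OCOC | intermediate
19 | 4-bromoanisole | COc1ccc(Br)cc1 | starting material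
20 | methyl (3R)-3-[4-chloro-2-methoxy-6-(methoxymethoxy)phenyl]-3-[(2R,3R)-2-(2,4-dimethoxyphenyl)-3-(3,5-dimethoxyphenyl)-4-methoxy-2,3-dihydro-1-benzofuran-6-yl]-2-(4-methoxyphenyl)propanoate, C2 epimers | COC(=O)C(c1ccc(OC)cc1)[C@H](c1cc(OC)c2c(c1)O[C@@H](c1ccc(OC)cc1OC)[C@@H]2c1cc(OC)cc(OC)c1)c1c(OC)cc(Cl)cc1OCOC | intermediate
21 | (3R)-3-[4-chloro-2-methoxy-6-(methoxymethoxy)phenyl]-3-[(2R,3R)-2-(2,4-dimethoxyphenyl)-3-(3,5-dimethoxyphenyl)-4-methoxy-2,3-dihydro-1-benzofuran-6-yl]-2-(4-methoxyphenyl)propanoic acid, C2 epimers | OC(=O)C(c1ccc(OC)cc1)[C@H](c1cc(OC)c2c(c1)O[C@@H](c1ccc(OC)cc1OC)[C@@H]2c1cc(OC)cc(OC)c1)c1c(OC)cc(Cl)cc1OCOC | intermediate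
22 | (2R,3R)-6-chloro-3-[(2R,3R)-2-(2,4-dimethoxyphenyl)-3-(3,5-dimethoxyphenyl)-4-methoxy-2,3-dihydro-1-benzofuran-6-yl]-4-methoxy-2-(4-methoxyphenyl)-2,3-dihydro-1-benzofuran | Clc1cc(OC)c2c(c1)O[C@@H](c1ccc(OC)cc1)[C@@H]2c1cc(OC)c2c(c1)O[C@@H](c1ccc(OC)cc1OC)[C@@H]2c1cc(OC)cc(OC)c1 | intermediate
23 | 4-methoxystyrene | C=Cc1ccc(OC)cc1 | starting material
24 | octamethyl ether of the target | COc1ccc(/C=C/c2cc(OC)c3c(c2)O[C@@H](c2ccc(OC)cc2)[C@@H]3c2cc(OC)c3c(c2)O[C@@H](c2ccc(OC)cc2OC)[C@@H]3c2cc(OC)cc(OC)c2)cc1 | intermediate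
25 | CNP0118407.2, (2R,3R)-3-[(2R,3R)-2-(2,4-dihydroxyphenyl)-3-(3,5-dihydroxyphenyl)-4-hydroxy-2,3-dihydro-1-benzofuran-6-yl]-2-(4-hydroxyphenyl)-6-[(E)-2-(4-hydroxyphenyl)ethenyl]-2,3-dihydro-1-benzofuran-4-ol | Oc1ccc(/C=C/c2cc(O)c3c(c2)O[C@@H](c2ccc(O)cc2)[C@@H]3c2cc(O)c3c(c2)O[C@@H](c2ccc(O)cc2O)[C@@H]3c2cc(O)cc(O)c2)cc1 | target

**Totals**
Total step count: 16. Longest linear sequence: 16 steps (from 1; coumarin 6 from step 3 is used again in step 10).

**Steps most likely to fail**

Step 8 (Proposed new method). Electron loss may occur at a dimethoxyarene ring or at the product instead of the carboxylate, leading to over-oxidation and dehydrogenation of the new ring. The ring closure may also be too slow, so that the cation loses the C3′ proton (alkene, C3′ erased) or is intercepted by HFIP or by the distal acetal oxygen. The fallback uses known, redox-neutral chemistry and sets out from 13. Esterification with N-hydroxyphthalimide (DIC, DMAP, CH2Cl2) gives the redox-active ester 1,3-dioxoisoindolin-2-yl (3R)-3-[4-chloro-2-methoxy-6-(methoxymethoxy)phenyl]-2-(2,4-dimethoxyphenyl)-3-(3,5-dimethoxyphenyl)propanoate F1. Organophotoredox radical–polar crossover decarboxylative etherification (phenothiazine catalyst, blue LED, MeOH/MeCN) then gives the benzylic methyl ether 5-chloro-2-[(1R)-2-(2,4-dimethoxyphenyl)-1-(3,5-dimethoxyphenyl)-2-methoxyethyl]-1-methoxy-3-(methoxymethoxy)benzene F2 without any strong oxidant. Catalytic TFA in HFIP/CH2Cl2 ionises the 2,4-dimethoxybenzylic ether, removes the MOM group and closes the ring under thermodynamic control, which comes back to the route at 14.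

Step 14 (Proposed new method). The unit-2 ring system, with its 2,4-dimethoxyphenyl-substituted benzylic ether, may be oxidised in competition with the carboxylate, causing dehydrogenation or opening of the ring already built. The less stabilised 4-methoxybenzylic cation may also eliminate before it is captured. The fallback sets out from 21. The N-hydroxyphthalimide ester of 21 F3 (DIC, DMAP) is submitted to the same organophotoredox decarboxylative etherification with methanol to give the C2 methyl ether of the unit-1 seco compound F4. Acid in HFIP/CH2Cl2 (TFA or CSA) then effects ionisation, loss of MOM and ring closure; a unit-2 C2′–O bond that opens reversibly recloses to the trans ring. The fallback comes back to the route at 22.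

Step 10. Protodeboronation of the valuable boronate may outrun insertion into the peri-methoxy coumarin, and catalyst control over the new centre may be incomplete. The fallback sets out from 15 and 6. Pd(II)-catalysed oxidative Heck coupling (Pd(OAc)2, 1,10-phenanthroline, O2, DMF) makes the C3–C6′ bond without a stereocentre and gives 7-chloro-4-[(2R,3R)-2-(2,4-dimethoxyphenyl)-3-(3,5-dimethoxyphenyl)-4-methoxy-2,3-dihydro-1-benzofuran-6-yl]-5-methoxy-2H-chromen-2-one F5. CuH-catalysed asymmetric conjugate reduction (Cu(OAc)2, the DTBM-Segphos enantiomer that gives 4R, (EtO)2MeSiH, t-BuOH, toluene) sets C3 and is expected to over-reduce to the (4R)-chroman-2-ol (lactol) F6. Oxidation of the lactol (TEMPO, PhI(OAc)2) comes back to the route at 16.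

**Further compounds**
F1 | step 8 | 1,3-dioxoisoindolin-2-yl (3R)-3-[4-chloro-2-methoxy-6-(methoxymethoxy)phenyl]-2-(2,4-dimethoxyphenyl)-3-(3,5-dimethoxyphenyl)propanoate | O=C(ON1C(=O)c2ccccc2C1=O)C(c1ccc(OC)cc1OC)[C@H](c1cc(OC)cc(OC)c1)c1c(OC)cc(Cl)cc1OCOC
F2 | step 8 | 5-chloro-2-[(1R)-2-(2,4-dimethoxyphenyl)-1-(3,5-dimethoxyphenyl)-2-methoxyethyl]-1-methoxy-3-(methoxymethoxy)benzene | COC(c1ccc(OC)cc1OC)[C@H](c1cc(OC)cc(OC)c1)c1c(OC)cc(Cl)cc1OCOC
F3 | step 14 | N-hydroxyphthalimide ester of 21 | O=C(ON1C(=O)c2ccccc2C1=O)C(c1ccc(OC)cc1)[C@H](c1cc(OC)c2c(c1)O[C@@H](c1ccc(OC)cc1OC)[C@@H]2c1cc(OC)cc(OC)c1)c1c(OC)cc(Cl)cc1OCOC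
F4 | step 14 | C2 methyl ether of the unit-1 seco compound (decarboxylated 21 with OMe at the 4-methoxybenzylic carbon) | COC(c1ccc(OC)cc1)[C@H](c1cc(OC)c2c(c1)O[C@@H](c1ccc(OC)cc1OC)[C@@H]2c1cc(OC)cc(OC)c1)c1c(OC)cc(Cl)cc1OCOC
F5 | step 10 | 7-chloro-4-[(2R,3R)-2-(2,4-dimethoxyphenyl)-3-(3,5-dimethoxyphenyl)-4-methoxy-2,3-dihydro-1-benzofuran-6-yl]-5-methoxy-2H-chromen-2-one | O=C1C=C(c2cc(OC)c3c(c2)O[C@@H](c2ccc(OC)cc2OC)[C@@H]3c2cc(OC)cc(OC)c2)c2c(OC)cc(Cl)cc2O1
F6 | step 10 | (4R)-7-chloro-4-[(2R,3R)-2-(2,4-dimethoxyphenyl)-3-(3,5-dimethoxyphenyl)-4-methoxy-2,3-dihydro-1-benzofuran-6-yl]-5-methoxy-3,4-dihydro-2H-chromen-2-ol, anomers | OC1C[C@H](c2cc(OC)c3c(c2)O[C@@H](c2ccc(OC)cc2OC)[C@@H]3c2cc(OC)cc(OC)c2)c2c(OC)cc(Cl)cc2O1
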